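The enzyme in this flask makes target from substrate, and Sunday's run, the same flask followed so far, reads target.

| flask | substrate | enzyme | remark |
|---|---|---|---|
| Sunday's | 0.10 M | 10 µM | the very flask that is asked about, followed so far |
| flask | 0.10 M | 10 µM |  |

Sunday's run (percent of the substrate charged): time / min: target / % = 4.00: 9.5; 6.00: 11.7; 10.0: 11.2; 20.0: 18.5; 30.0: 19.0; 50.0: 22.9

(readings scatter by 1 percentage point)

- what was read earlier has a scatter of 1 percentage point, one standard deviation
- no earlier run changes the charge of enzyme; that part of a forecast is a guess

- apparent order in enzyme when 10% of the substrate are converted (percent change of the rate of making target for one percent more enzyme charged)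
- factor on the rate of making target when 10% of the substrate are converted if enzyme is charged twice over

I built a ladder of times from these readings, fastest rung first. The first reading gave the early rate of making target:

early rate = 2.38 mM/min

I assumed that target took all the substrate used, and so placed the mark of 10% conversion at:

time of the mark = 4.21 min

The next rung was the quantity I carried. The stall time, the time the early rate needs to make the amount of target in the last reading, came to:

stall time = 9.64 min

The top rung was a crawl. Between 30.0 min and 50.0 min the readings gave a late rate of 0.195 mM/min, far slower than the early rate.

My mark stood at 0.437 of the stall time, earlier than the stall. So I took the rate there as still near the early rate and proportional to enzyme, which gave an order of 1 and a factor of 2. This was a guess, since no run changed the enzyme.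

The forecast stood above me at 1.1 and 2.2, in its words “no enzyme variation was tried, so I skew upward”.

The flask gave an order of 0.88 and a factor of 1.80, both below my reckoning. The mark came at 0.440 min, which is 0.0456 of the stall time.

    substrate + enzyme → target + enzyme, rate k1*[substrate]*[enzyme]/(1 + ([substrate]/Km1) + ([target]/Kp1)) (2.50 mM, 0.120 M, k = 1.30 × 10⁵ /M/min)
    2 substrate → self-condensation product (k = 1.10 /M/min)
    2 enzyme → spent catalyst (k = 18000 /M/min)

At the start substrate condensed with itself, using substrate 6.9 times as fast as the enzyme step did, and the self-condensation had half of its turnover up to 4.00 h behind it at 2.92 min. The enzyme step ran on while enzyme paired off into spent catalyst, reaching half of its own turnover up to that time at 10.2 min, near the stall time, and at 4.00 h target stood at 26.4% with 0.092% left of the substrate, the limiting reagent.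

The numbers in the tables come from a simulation from invented constants.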